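At the start of noon, substrate went 3.8 times as fast into intermediate as into side product, so I watched that ratio as the second reagent grew.

| setting | noon | spring | summer | dawn |
|---|---|---|---|---|
| substrate | 5.0 mM | 5.0 mM | 5.0 mM | 5.0 mM |
| partner | 3.00 equiv | 3.00 equiv | 3.00 equiv | 3.00 equiv |
| second reagent | 0.500 equiv | 1.00 equiv | 2.00 equiv | 4.00 equiv |
| protic impurity | 0.100 mM | 0.100 mM | 0.100 mM | 0.100 mM |
| time | 6.0 s | 6.0 s | 6.0 s | 6.0 s |

    substrate + partner → intermediate (k1 = 200 M⁻¹ s⁻¹)
    second reagent + intermediate → target (k2 = 950 M⁻¹ s⁻¹)
    substrate + second reagent → side product (k3 = 320 M⁻¹ s⁻¹)
    target → over-reaction product (k4 = 0.0011 s⁻¹)
    second reagent + protic impurity → quenched reagent (k5 = 2800 M⁻¹ s⁻¹)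

- amount of target at the end, in percent of the substrate charged for noon, spring, summer, dawn, in this order
- the shape of the row from first to last (hardly changes / rises all the way / falls, then rises / falls all the way / rises, then falls)

- "hardly changes" means that all values lie within two and a half points (for a concentration: within two and a half percent of the largest)
- run time (noon): 6.0 s

I wrote b for the partner and d for the second reagent, both as fractions of the substrate charge. Substrate has two exits, so the part that leaves towards intermediate is the first-step constant times b, divided by that product plus the third-step constant times d.

At the charge this part was 65.2% for spring and 48.4% for summer. In noon, intermediate had a half-life of 0.29 s by step 2 against a run of 6.0 s, and summer carries more second reagent. Target's half-life of 11 min was long against the run. So in summer I counted that part as target.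

But b and d do not stay at their charge. The side exit costs one second reagent at once, the intermediate exit costs one only when step 2 has run, and the impurity takes a correction of 2.00%. So I reckoned only the change. Half-way through the substrate, b had lost half of the share, and d had lost the correction and the side part. In summer, at the charge, substrate's half-life by both exits was 0.112 s and intermediate's by step 2 was 0.0730 s, so d had also lost part of the intermediate made by then, and I counted half of it as passed on. For summer this gave 51.8%, the half-way branch share, meaning the part of substrate going towards intermediate when half of it is used.

Noon is different, since there the second reagent is the limiting reagent: about 48.0% remained for target and side product together. With noon below that, spring near 65.2%, summer near 51.8% and dawn's share at the charge at 31.9%, I committed to a row with the shape rises, then falls.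

The forecast gave 34%, 68%, 53% and 34%, rises, then falls, on the ground that “the direct substrate reaction outcompetes the partner”.

The flask gave 33.5%, 67.0%, 52.0% and 33.2%: rises, then falls. Summer held 52.0% of target against my 51.8%, and its second reagent stood at 49.0% of its own charge, where the count of one per substrate gave 49.0%. For dawn, the share at the charge is 31.9% and the half-way branch share is 33.3%; the dawn flask ended with 33.2% of target.

The numbers of this flask were drawn at random within sensible limits; no experiment stands behind them.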